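| flask | starting material | second substrate | free catalyst | temperature | remark | time |
|---|---|---|---|---|---|---|
| midnight | 0.0010 M | 1.5 mM | 10 µM | 100 °C | run made earlier |  |
| spring | 5.0 × 10⁻⁴ M | 1 mM | 10 µM | 100 °C | run made earlier |  |
| north | 0.0010 M | 1.00 mM | 6.0 µM | 115 °C |  | 6.0 min |
| north-east | 0.0010 M | 1.00 mM | 10 µM | 100 °C |  | 10 min |

| run | time / s | target / % |
|---|---|---|
| midnight | 10.0 | 4 |
| midnight | 20.0 | 6 |
| midnight | 50.0 | 13 |
| midnight | 120 | 18 |
| spring | 30.0 | 11 |
| spring | 60.0 | 14 |
| spring | 90.0 | 20 |
| spring | 120 | 25 |

(standard deviation of a reading: 2 percentage points)

- the earlier runs do not show what temperature does; that part of a forecast is a guess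
- a reading or a percentage of target counts all its forms, free or not
- no earlier run changes the charge of free catalyst; that part of a forecast is a guess

* which one finishes higher in amount of target, in percent of the starting material charged ("neither" within 2 percentage points) (north / north-east / neither)
* amount of target at the end, in percent of the starting material charged, north
* amount of target at the end, in percent of the starting material charged, north-east

1. The ratio to watch is target percent in the spring run over that in the midnight run. It reads 1.08 at 60.0 s against 50.0 s, and 1.39 at 120 s, each with a scatter of 2 percentage points on every reading. The spring run holds 0.500 of the starting material of the midnight run, so a fixed amount of target per catalyst charged gives a ratio of 2. The last ratio lies nearer 1 than 2.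

2. Follow one catalyst molecule at fixed temperature. Of the forks open to it when it stands free, the reckoning here weighs two: it takes up starting material or it dies, and the odds of the first are taken to go with the starting material present. On that reckoning each catalyst charged removes a fixed fraction of the starting material before it dies, not a fixed amount (pseudo-first-order in starting material).

3. The reach of the catalyst is the natural logarithm of charged over left, per amount of catalyst charged. Taking the readings at 120 s as ends, though the spring run is still higher there than at 90.0 s, their mean leaves 78.5%, which reads as a reach of 24.2 /mM, with the scatter of those readings.

4. North-east looks nearly like the midnight run: same starting material, catalyst and temperature, but 1.00 mM of second substrate against 1.5 mM. The spring run has 0.667 of the midnight second substrate, but it differs in starting material as well, so these two runs do not separate the two settings; the reckoning here assumes that the reach does not change with second substrate. North-east runs longer than those readings and should end near 21.5%.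

5. North at the same reach gives 13.5%, but no run shows what 115 °C does to the reach. The reckoning here commits to north-east ahead on its larger charge of free catalyst, 10 µM against 6.0 µM, and leaves the effect of temperature as a guess.

6. The forecast also puts north-east ahead, with 12% for north and 17% for north-east, the latter lower than this reckoning, on the ground that target “scales roughly with the second substrate”.

7. The flasks give 7.00% in north and 22.0% in north-east, so north-east finishes higher. North-east already stands at 22.0% after 5.00 min, with spent catalyst at 99.8% of the catalyst charged, and it still shows 22.0% after 100 min.

    free catalyst + target ⇌ idle complex (K = 1400 /M, k = 53.9 /M/s, Ea = 58.0 kJ/mol, ΔH = 44.0 kJ/mol)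
    free catalyst → spent catalyst (k = 0.0515 /s, Ea = 112 kJ/mol)
    second substrate + free catalyst ⇌ catalyst intermediate B (K = 1040 /M, k = 4810 /M/s, Ea = 40.0 kJ/mol, ΔH = 12.0 kJ/mol)
    catalyst intermediate A → free catalyst + target (k = 7.41 /s, Ea = 81.0 kJ/mol)
    starting material + free catalyst ⇌ catalyst intermediate A (K = 540 /M, k = 1880 /M/s, Ea = 42.0 kJ/mol, ΔH = 8.00 kJ/mol)
    catalyst intermediate B → free catalyst + second product (k = 0.791 /s, Ea = 86.0 kJ/mol)
    (constants at 100 °C)

The 78% of starting material left in north-east gives a reach of 24.8 /mM. A neighbour flask repeats north-east with 4.0 × 10⁻⁵ M of free catalyst, 4.00 times the charge. The reach read from the early runs leaves 38.0% of the starting material there and gives 62.0% of target. In that neighbour flask spent catalyst reaches >99.9%, starting material stands at 37.1%, and target stands at 62.9%.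

(Readings and results stem from a simulated flask with made-up constants; noise was put on by code.)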